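**Strategy.** The hexadecyl chain (C1′–C16′, counted from furan C5) is cut at the unfunctionalised C3′–C4′ methylene–methylene bond. The key step is a photocatalytic decarboxylative radical conjugate addition: myristic acid loses CO2 to give the tridecyl radical (C4′–C16′), which adds to the terminal CH2 (C3′) of a 5-acryloyl-2-furylacetate. It exploits the nucleophilic furan C5, which accepts an acyl group, so that a temporary C1′ ketone, conjugated to the ring and to C2′=C3′, activates C3′. One operation assembles the whole C22 skeleton from an unactivated fatty acid. A Wolff–Kishner reduction then erases the C1′ carbonyl and frees the acetic acid.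

Key step: step 2

Remark: the target has no stereocentre and no stereogenic double bond, so it is a single achiral compound and no step needs stereocontrol.

**Step 1**
Reactants: 1 methyl 2-(furan-2-yl)acetate; 2 3-chloropropanoic acid
Product: 4 methyl 2-(5-prop-2-enoylfuran-2-yl)acetate, via β-chloroketone 3 (not isolated)
Conditions: 2 (1.2 equiv), (CF3CO)2O (1.5 equiv), CH2Cl2, 0 °C → rt; aq. NaHCO3 wash; then Et3N (1.5 equiv), BHT (cat.), CH2Cl2, 0 °C → rt; used at once
Reagents that add atoms: none
Why: Friedel–Crafts acylation, in which the mixed anhydride preformed from 2 and trifluoroacetic anhydride acylates the free α-position (C5) of the electron-rich 2-alkylfuran without a Lewis acid, after which the β-chloroketone 3 should lose HCl with triethylamine (E1cB elimination) to give the vinyl ketone.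

**Step 2**
Reactants: 4 methyl 2-(5-prop-2-enoylfuran-2-yl)acetate; 5 tetradecanoic acid (myristic acid)
Product: 6 methyl 2-(5-hexadecanoylfuran-2-yl)acetate
Conditions: 5 (1.5 equiv), 9-mesitylacridine (10 mol%), Cu(MeCN)4BF4 (10 mol%), CH2Cl2, 400 nm LED, rt, Ar
Reagents that add atoms: none
Why: The acridine forms a hydrogen-bonded complex with 5 and, on excitation, oxidises it by proton-coupled electron transfer; the acyloxy radical loses CO2 to give the nucleophilic tridecyl radical, which adds to the electron-poor terminal CH2 (C3′) of 4, and the resulting α-keto radical is reduced and protonated by the acridinyl radical/copper couple, which returns both catalysts. The closest known reaction type is the photocatalytic direct decarboxylative Giese reaction (radical conjugate addition) of unactivated aliphatic carboxylic acids with enones. No ring is closed and no stereocentre is formed. The step needs decarboxylation of 5 only, which is secured by carrying the furylacetic acid as its methyl ester, since an ester cannot form an acyloxy radical. It needs attack at C3′ and not at the furan ring or the carbonyl group, which is secured by the polarity match between the nucleophilic primary radical and the unhindered β-CH2 of the furoyl-conjugated alkene. It needs mono-addition, which is secured by the electrophilic character of the adduct radical, which should be reduced before it can add to a second electron-poor enone, and by the excess of 5.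

**Step 3**
Reactants: 6 methyl 2-(5-hexadecanoylfuran-2-yl)acetate
Product: 8 2-(5-hexadecylfuran-2-yl)acetic acid, via hydrazone carboxylate 7 (not isolated)
Conditions: N2H4·H2O (5 equiv), KOH (6 equiv), diethylene glycol, 130 °C; then 195 °C with removal of water; then cold 1 M HCl to pH 3
Reagents that add atoms: potassium hydroxide, [K+].[OH-] (oxygen of the CO2H group); hydrazine, NN (nitrogen atoms of intermediate 7 only, lost as N2 before 8)
Why: Wolff–Kishner reduction in a high-boiling glycol, in which hydroxide saponifies the methyl ester while hydrazine condenses with the aryl ketone, and base-induced loss of N2 from hydrazone 7 should leave the C1′ methylene on the base-stable furan.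

**Compound list**
1 | methyl 2-(furan-2-yl)acetate | COC(=O)Cc1ccco1 | starting material
2 | 3-chloropropanoic acid | OC(=O)CCCl | starting material
3 | methyl 2-[5-(3-chloropropanoyl)furan-2-yl]acetate | COC(=O)Cc1ccc(C(=O)CCCl)o1 | intermediate
4 | methyl 2-(5-prop-2-enoylfuran-2-yl)acetate | COC(=O)Cc1ccc(C(=O)C=C)o1 | intermediate
5 | tetradecanoic acid (myristic acid) | CCCCCCCCCCCCCC(=O)O | starting material
6 | methyl 2-(5-hexadecanoylfuran-2-yl)acetate | CCCCCCCCCCCCCCCC(=O)c1ccc(CC(=O)OC)o1 | intermediate
7 | potassium 2-[5-(1-hydrazinylidenehexadecyl)furan-2-yl]acetate | CCCCCCCCCCCCCCCC(=NN)c1ccc(CC(=O)[O-])o1.[K+] | intermediate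
8 | 2-(5-hexadecylfuran-2-yl)acetic acid | CCCCCCCCCCCCCCCCc1ccc(CC(=O)O)o1 | target

**Total step count:** 3
**Longest linear sequence:** 3 steps (1 → 4 → 6 → 8)

**Steps most likely to fail**

Step 2 (key step). The unstabilised primary tridecyl radical may form too slowly from the unactivated acid, so that the vinyl ketone is consumed by telomerisation or light-induced polymerisation before it is alkylated. The fallback makes the same C3′–C4′ bond by a polar, two-electron route that sets out from 4. Commercial 1-bromotridecane F1 would be converted with Mg in THF into tridecylmagnesium bromide F2. F2 would be added to 4 under copper catalysis (CuBr·SMe2 10 mol%, Me3SiCl, THF, −78 °C; 1,4-addition, at which temperature the ester should not react). The silyl enol ether methyl 2-{5-[1-(trimethylsilyloxy)hexadec-1-en-1-yl]furan-2-yl}acetate F3 (E/Z geometry irrelevant) would be hydrolysed on work-up with dilute aqueous acid. The fallback comes back to the route at 6.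

Step 1. The electron-rich furan may oligomerise under the acidic acylation conditions or be trifluoroacetylated instead, and the β-chloroketone may polymerise during the elimination. The fallback sets out from 1 and builds the enone in C1 + C2 fashion under non-acidic end conditions. Vilsmeier–Haack formylation (POCl3, DMF, 0 °C → rt; aq. NaOAc) should give methyl 2-(5-formylfuran-2-yl)acetate F4. Addition of vinylmagnesium bromide (THF, −78 °C; the aldehyde should react much faster than the ester) should give racemic methyl 2-[5-(1-hydroxyprop-2-en-1-yl)furan-2-yl]acetate F5, whose carbinol centre is erased in the next operation. Oxidation with activated MnO2 (CH2Cl2, rt) comes back to the route at 4.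

Step 3. Under the hot alkaline conditions the hydrazone may be converted only in part (azine formation), or the furylacetate may degrade by decarboxylation. The fallback sets out from 6 and deoxygenates under near-neutral conditions. TsNHNH2 (EtOH, 60 °C) should give the tosylhydrazone methyl 2-(5-{1-[2-(4-methylbenzenesulfonyl)hydrazinylidene]hexadecyl}furan-2-yl)acetate F6. Hydride reduction with catecholborane (CHCl3, 0 °C), then NaOAc·3H2O at reflux, should give methyl 2-(5-hexadecylfuran-2-yl)acetate F7 with loss of sulfinate and N2. Saponification (LiOH, THF/H2O, rt; mild acidification) comes back to the route at 8.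

**Further compounds**
F1 | step 2 | 1-bromotridecane (commercial starting material of the fallback) | CCCCCCCCCCCCCBr
F2 | step 2 | tridecylmagnesium bromide | CCCCCCCCCCCCC[Mg]Br
F3 | step 2 | methyl 2-{5-[1-(trimethylsilyloxy)hexadec-1-en-1-yl]furan-2-yl}acetate | CCCCCCCCCCCCCCC=C(O[Si](C)(C)C)c1ccc(CC(=O)OC)o1
F4 | step 1 | methyl 2-(5-formylfuran-2-yl)acetate | COC(=O)Cc1ccc(C=O)o1
F5 | step 1 | methyl 2-[5-(1-hydroxyprop-2-en-1-yl)furan-2-yl]acetate (racemic) | COC(=O)Cc1ccc(C(O)C=C)o1
F6 | step 3 | methyl 2-(5-{1-[2-(4-methylbenzenesulfonyl)hydrazinylidene]hexadecyl}furan-2-yl)acetate | CCCCCCCCCCCCCCCC(=NNS(=O)(=O)c1ccc(C)cc1)c2ccc(CC(=O)OC)o2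
F7 | step 3 | methyl 2-(5-hexadecylfuran-2-yl)acetate | CCCCCCCCCCCCCCCCc1ccc(CC(=O)OC)o1
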